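All constants were drawn at random within sensible limits.

A chain cannot begin until E has become J, and a J that stands unreacted at the end has begun nothing.

Q 2.0 × 10⁻⁴ M; D 0.00400 mM; E 5 mol%; time 1.0 min

    Q + J → Z + L (k1 = 43 /M/s)
    Q + Z → L + Z, rate k2*[Z]*[Q] (k2 = 3300 /M/s)
    E → J (k3 = 0.12 /s)
    2 Z → Z2 (k4 = 3100 /M/s)
    D + Q → D.Q (k5 = 1800 /M/s)

- where a step has two of a species, its rate is k times that concentration squared, and two are used at each turn
- the average divides the monomer in chains by the number of chains begun, living and dead together
- run time (flask): 1.0 min

1. average number of monomer units in a chain (chains begun, living or dead) at 1.0 min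
2. part of the Q that has reacted at 1.0 min

Does E hold things up? Hardly: its half-life is 0.096 min, shorter than the run, and its mean life is 8.33 s.

Then what sets the number of chains? J itself. With Q held as charged, J goes pseudo-first-order, with a half-life of 1.34 min. That is longer than the run. So I count the start-up number, the J half-lives that fit into the run after E's mean life: 0.641. The share of the charge that has begun chains is then 35.9%, which makes 3.59 µM of chains.

And the monomer? D has a half-life of 1.9 s, far shorter than the run, so it takes its own charge of Q early. Z climbs in a straight line to that chain count, which gives a growth exponent of 0.306. So I commit to dp 14.4 and c 27.8%.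

Where is that weak? Coupling. At that count Z has a half-life of 45.0 s, shorter than the run, so I read my c as high.

The forecast gives dp 12.7 and c 23%, and it parts from my straight climb of Z on the living ends: “the living ends build to about 2 µM and are still not quite at steady state under coupling”.

The flask gives dp 15.0 and c 26.2%.

With J at 6.77 × 10⁻⁶ M, the flask has begun chains from 32.3% of its charge, against my 35.9%. The neighbour with 12 mol% of E has the same Q, time and start-up number, and shows 29.4%. The flask is not at rest at 1.0 min. At 10.0 min its Q has fallen from 74% to 7.53%, c has reached 92.5% and dp 23.8. Chains have begun from 76.0% of the charge by then, and J still stands at 2.40 × 10⁻⁶ M.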